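**Retrosynthetic overview**

- Prostanoid numbering is used: C9 ring carbonyl, C10 C–Cl, C11 ring CH=, C12 C–OAc, C8 ring carbon of the exocyclic C7=C8 bond. The target comes from desilylation and acetylation of its 12-silyl ether, itself made by a stereoretentive Suzuki–Miyaura coupling (C6–C7) of a C7 (Z)-enol triflate with an (E)-alkenylboronate carrying C1–C6. This sets 5E and 7Z.
- The enol triflate comes from chelate-controlled formylation/triflation at C8 of a 2-chloro-4-silyloxy-4-octenylcyclopentenone. That enone is obtained as one enantiomer from the racemate by catalyst-controlled carbonyl reduction, separation of diastereomers and re-oxidation (secures C12).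
- The cyclopentenone, the only ring, is made by a (3+2) annulation that forms C8–C9 and C11–C12 in one flask. The methyl-side lithium enolate of (Z)-dec-4-en-2-one (C8, C12, ω-chain) adds to a 2-chloro-3-(phenylsulfanyl)acryloylsilane (C9, C10 with its chlorine, C11); 1,2-Brook rearrangement and ring closure follow.
- Enabling feature: in the ring C8–C9(=O)–C10(Cl)=C11–C12(O), the oxygen-bearing C12 is flanked by C8 (alpha to the C9 carbonyl) and C11 (beta to it). C12 can therefore be a ketone carbonyl whose own enolate carbon is C8, while C9–C10–C11 is an acylsilane that is electrophilic at C9 and, after silyl migration to oxygen, nucleophilic at C11.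
- Fragments: the acylsilane from a propargyl silyl ether (retro-Brook, oxidation, thiol addition, chlorination); the enolate from (Z)-oct-2-en-1-ol and ethynylmagnesium bromide via a 1-alken-2-yl acetate; the boronate from methyl hex-5-ynoate.

Key step: step 8

Remark: the target is read as the 5E,7Z,14Z isomer (C6 on the side of the C9 carbonyl) with R configuration at C12. Ring compounds are racemic up to step 9 and single enantiomers from step 10 on.

Step 1
Reactants: 1 tert-butyldimethyl(prop-2-yn-1-yloxy)silane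
Product: 2 1-[tert-butyl(dimethyl)silyl]prop-2-yn-1-ol (racemic)
Conditions: n-BuLi (1.05 equiv), THF, −78 °C; s-BuLi (1.2 equiv), −78 to −30 °C; aq. NH4Cl
Reagents that add atoms: none
Why: Retro-Brook (1,2-silyl O-to-C) rearrangement of the dilithiated propargyl silyl ether, driven by the O–Li bond, is an established entry to 1-silylprop-2-yn-1-ols.

Step 2
Reactants: 2 1-[tert-butyl(dimethyl)silyl]prop-2-yn-1-ol
Product: 3 1-[tert-butyl(dimethyl)silyl]prop-2-yn-1-one
Conditions: Dess–Martin periodinane (1.2 equiv), CH2Cl2, 0 °C to rt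
Reagents that add atoms: none
Why: Dess–Martin oxidation converts the α-silyl carbinol into the ynoylsilane under non-basic conditions, so the alkoxide needed for a Brook rearrangement never forms.

Step 3
Reactants: 3 1-[tert-butyl(dimethyl)silyl]prop-2-yn-1-one
Product: 4 (2E)-1-[tert-butyl(dimethyl)silyl]-3-(phenylsulfanyl)prop-2-en-1-one
Conditions: thiophenol (1.0 equiv), Et3N (5 mol%), CH2Cl2, 0 °C to rt
Reagents that add atoms: thiophenol, Sc1ccccc1
Why: Amine-catalysed thia-Michael addition to the ynone gives the β-sulfanyl enoylsilane, which should equilibrate to the E isomer (its geometry is of no consequence later).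

Step 4
Reactants: 4 (2E)-1-[tert-butyl(dimethyl)silyl]-3-(phenylsulfanyl)prop-2-en-1-one
Product: 5 (2Z)-1-[tert-butyl(dimethyl)silyl]-2-chloro-3-(phenylsulfanyl)prop-2-en-1-one
Conditions: N-chlorosuccinimide (1.05 equiv), CH2Cl2, 0 °C
Reagents that add atoms: N-chlorosuccinimide, O=C1CCC(=O)N1Cl
Why: Electrophilic α-chlorination of the push-pull (vinylogous thioester) alkene proceeds through the sulfur-stabilised cation and loss of the α-proton, leaving the acylsilane untouched.

Step 5
Reactants: 6 (2Z)-oct-2-en-1-ol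
Product: 7 (2Z)-1-bromooct-2-ene
Conditions: CBr4 (1.2 equiv), PPh3 (1.25 equiv), CH2Cl2, 0 °C
Reagents that add atoms: carbon tetrabromide, BrC(Br)(Br)Br
Why: The Appel reaction replaces the primary allylic hydroxyl by bromide under neutral conditions without touching the Z alkene.

Step 6
Reactants: 7 (2Z)-1-bromooct-2-ene; 8 ethynylmagnesium bromide
Product: 9 (4Z)-dec-4-en-1-yne
Conditions: CuCl (10 mol%), THF, 0 to 40 °C
Reagents that add atoms: none
Why: Copper-catalysed SN2 coupling of an alkynyl Grignard reagent with a primary allylic bromide gives the skipped (1,4-) enyne with retention of the Z geometry.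

Step 7
Reactants: 9 (4Z)-dec-4-en-1-yne
Product: 10 (4Z)-deca-1,4-dien-2-yl acetate
Conditions: AcOH (1.3 equiv), [RuCl2(p-cymene)]2 (1 mol%), tri(2-furyl)phosphine (2 mol%), Na2CO3 (4 mol%), toluene, 50 °C
Reagents that add atoms: acetic acid, CC(=O)O
Why: Ruthenium-catalysed Markovnikov hydro-acyloxylation of the terminal alkyne gives the 1-alken-2-yl acetate, a regiodefined store for the methyl-side enolate that deprotonation of the β,γ-unsaturated ketone would not give cleanly.

Step 8
Reactants: 10 (4Z)-deca-1,4-dien-2-yl acetate; 5 (2Z)-1-[tert-butyl(dimethyl)silyl]-2-chloro-3-(phenylsulfanyl)prop-2-en-1-one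
Product: 13 tert-butyl({2-chloro-4-[(2Z)-oct-2-en-1-yl]-3-(phenylsulfanyl)-4-[(triethylsilyl)oxy]cyclopent-1-en-1-yl}oxy)dimethylsilane (racemic), via lithium enolate 11 (not isolated), via siloxyallyl anion 12 (not isolated)
Conditions: MeLi (2.0 equiv), THF, 0 °C; then 5, −80 to −30 °C; then Et3SiOTf (2.5 equiv), −78 °C; aq. NaHCO3
Reagents that add atoms: triethylsilyl trifluoromethanesulfonate, CC[Si](CC)(CC)OS(=O)(=O)C(F)(F)F
Why: The kinetic enolate 11, released from the enol acetate by MeLi, adds with C8 to the acylsilane carbonyl C9 (C8–C9 bond); the α-silyl alkoxide then undergoes 1,2-Brook rearrangement to the siloxyallyl anion 12, whose charge at C11 is stabilised by sulfur, and C11 adds to the C12 ketone (C11–C12 bond) before the tertiary alkoxide is capped as the triethylsilyl ether. The closest known reaction type is the Brook-rearrangement-mediated (3+2) annulation of β-(phenylsulfanyl)acryloylsilanes with lithium enolates of methyl ketones, which gives precursors of 4-alkyl-4-hydroxycyclopentenones. The cyclopentene ring is closed by a 5-exo-trig attack of the carbanion on the C12 carbonyl, with the new C9=C10 enol ether inside the ring. C12 is formed without absolute control (racemate; its configuration is secured in steps 10 and 11), and its relation to C11, set by lithium bridging between alkoxide and sulfur, is irrelevant because C11 becomes sp2 in step 9. The step needs 1,2-addition instead of conjugate addition to 5 and an enolate on the methyl side only: the strongly electrophilic acylsilane carbonyl at −80 °C should secure the first, and making 11 from the enol acetate instead of deprotonating the ketone, whose C13 methylene is doubly activated, secures the second.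

Step 9
Reactants: 13 tert-butyl({2-chloro-4-[(2Z)-oct-2-en-1-yl]-3-(phenylsulfanyl)-4-[(triethylsilyl)oxy]cyclopent-1-en-1-yl}oxy)dimethylsilane
Product: 16 2-chloro-4-[(2Z)-oct-2-en-1-yl]-4-[(triethylsilyl)oxy]cyclopent-2-en-1-one (racemic), via β-sulfanyl ketone 14 (not isolated), via β-keto sulfoxide 15 (not isolated)
Conditions: Bu4NF (1.05 equiv), AcOH (1.5 equiv), THF, −40 °C; then mCPBA (1.0 equiv), CH2Cl2, −78 °C; then Et3N, −78 °C to rt
Reagents that add atoms: none
Why: Buffered fluoride should cleave only the silyl enol ether, chemoselective sulfide oxidation at −78 °C gives the β-keto sulfoxide, and sulfoxide elimination toward the acidic C10–H (the only β-hydrogen) forms the 2-chloro enone.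

Step 10
Reactants: 16 2-chloro-4-[(2Z)-oct-2-en-1-yl]-4-[(triethylsilyl)oxy]cyclopent-2-en-1-one (racemic)
Product: 17 (1R,4S)-2-chloro-4-[(2Z)-oct-2-en-1-yl]-4-[(triethylsilyl)oxy]cyclopent-2-en-1-ol
Conditions: (S)-2-methyl-CBS-oxazaborolidine (20 mol%), catecholborane (1.5 equiv), toluene, −78 °C; separation of the two diastereomers by chromatography
Reagents that add atoms: none
Why: The Corey–Bakshi–Shibata reduction is used as a parallel kinetic resolution: the catalyst should set the new carbinol centre as 1R in both enantiomers of 16 (chlorovinyl arm as the large group), which turns the two C4 antipodes into separable diastereomers, of which the (1R,4S) isomer is kept.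

Step 11
Reactants: 17 (1R,4S)-2-chloro-4-[(2Z)-oct-2-en-1-yl]-4-[(triethylsilyl)oxy]cyclopent-2-en-1-ol
Product: 18 (4S)-2-chloro-4-[(2Z)-oct-2-en-1-yl]-4-[(triethylsilyl)oxy]cyclopent-2-en-1-one
Conditions: Dess–Martin periodinane (1.3 equiv), CH2Cl2, 0 °C to rt
Reagents that add atoms: none
Why: Dess–Martin oxidation of the allylic alcohol returns the enone with the C4 stereocentre untouched, the carbinol centre of step 10 having served only for the separation.

Step 12
Reactants: 18 (4S)-2-chloro-4-[(2Z)-oct-2-en-1-yl]-4-[(triethylsilyl)oxy]cyclopent-2-en-1-one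
Product: 20 (Z)-{(5R)-3-chloro-5-[(2Z)-oct-2-en-1-yl]-2-oxo-5-[(triethylsilyl)oxy]cyclopent-3-en-1-ylidene}methyl trifluoromethanesulfonate, via lithium hydroxymethylene enolate 19 (not isolated)
Conditions: LiN(SiMe3)2 (1.1 equiv), THF, −78 °C; 2,2,2-trifluoroethyl formate (1.3 equiv), −78 °C; then PhNTf2 (1.2 equiv), −78 to 0 °C; aq. NH4Cl
Reagents that add atoms: 2,2,2-trifluoroethyl formate, O=COCC(F)(F)F; N-phenylbis(trifluoromethanesulfonimide), O=S(=O)(N(c1ccccc1)S(=O)(=O)C(F)(F)F)C(F)(F)F
Why: Deprotonation is possible only at C8 (the sole enolisable position), Claisen-type C-formylation with the activated formate gives the lithium-chelated hydroxymethylene enolate 19, and O-sulfonylation of this chelate should place the triflate cis to the ring carbonyl (Z enol triflate).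

Step 13
Reactants: 21 methyl hex-5-ynoate
Product: 22 methyl (5E)-6-(4,4,5,5-tetramethyl-1,3,2-dioxaborolan-2-yl)hex-5-enoate
Conditions: pinacolborane (1.1 equiv), Cp2Zr(H)Cl (5 mol%), Et3N (10 mol%), neat, 60 °C
Reagents that add atoms: pinacolborane, CC1(C)OBOC1(C)C
Why: Zirconium-catalysed syn-hydroboration of the terminal alkyne with pinacolborane gives the (E)-alkenylboronate regio- and stereoselectively, and the ester is tolerated.

Step 14
Reactants: 20 (Z)-{(5R)-3-chloro-5-[(2Z)-oct-2-en-1-yl]-2-oxo-5-[(triethylsilyl)oxy]cyclopent-3-en-1-ylidene}methyl trifluoromethanesulfonate; 22 methyl (5E)-6-(4,4,5,5-tetramethyl-1,3,2-dioxaborolan-2-yl)hex-5-enoate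
Product: 23 methyl (5E,7Z,12R,14Z)-10-chloro-9-oxo-12-[(triethylsilyl)oxy]prosta-5,7,10,14-tetraen-1-oate
Conditions: PdCl2(dppf) (5 mol%), K3PO4 (3 equiv), THF/H2O (10:1), rt
Reagents that add atoms: none
Why: Suzuki–Miyaura coupling of the vinylogous acyl triflate proceeds with retention at both sp2 carbons (zerovalent palladium inserts into the C–OTf bond much faster than into the vinyl C–Cl bond), so the C6–C7 bond should form with the 5E,7Z geometry.

Step 15
Reactants: 23 methyl (5E,7Z,12R,14Z)-10-chloro-9-oxo-12-[(triethylsilyl)oxy]prosta-5,7,10,14-tetraen-1-oate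
Product: 24 methyl (5E,7Z,12R,14Z)-10-chloro-12-hydroxy-9-oxoprosta-5,7,10,14-tetraen-1-oate
Conditions: HF·pyridine, pyridine, THF, 0 °C
Reagents that add atoms: none
Why: Fluoride-mediated desilylation under buffered, mildly acidic conditions frees the tertiary alcohol without conjugate addition to the dienone.

Step 16
Reactants: 24 methyl (5E,7Z,12R,14Z)-10-chloro-12-hydroxy-9-oxoprosta-5,7,10,14-tetraen-1-oate
Product: 25 methyl (5E,7Z,12R,14Z)-12-acetoxy-10-chloro-9-oxoprosta-5,7,10,14-tetraen-1-oate
Conditions: Ac2O (5 equiv), DMAP (0.2 equiv), Et3N, CH2Cl2, rt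
Reagents that add atoms: acetic anhydride, CC(=O)OC(C)=O
Why: Nucleophile-catalysed acetylation (acyl transfer through the N-acetylpyridinium ion) esterifies the hindered tertiary alcohol, which cannot eliminate because C8 carries no hydrogen.

**Compound list**

1 | tert-butyldimethyl(prop-2-yn-1-yloxy)silane | C#CCO[Si](C)(C)C(C)(C)C | starting material
2 | 1-[tert-butyl(dimethyl)silyl]prop-2-yn-1-ol (racemic) | C#CC(O)[Si](C)(C)C(C)(C)C | intermediate
3 | 1-[tert-butyl(dimethyl)silyl]prop-2-yn-1-one | C#CC(=O)[Si](C)(C)C(C)(C)C | intermediate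
4 | (2E)-1-[tert-butyl(dimethyl)silyl]-3-(phenylsulfanyl)prop-2-en-1-one | O=C(/C=C/Sc1ccccc1)[Si](C)(C)C(C)(C)C | intermediate
5 | (2Z)-1-[tert-butyl(dimethyl)silyl]-2-chloro-3-(phenylsulfanyl)prop-2-en-1-one | O=C(/C(Cl)=C/Sc1ccccc1)[Si](C)(C)C(C)(C)C | intermediate
6 | (2Z)-oct-2-en-1-ol | CCCCC/C=C\CO | starting material
7 | (2Z)-1-bromooct-2-ene | CCCCC/C=C\CBr | intermediate
8 | ethynylmagnesium bromide | C#C[Mg]Br | starting material
9 | (4Z)-dec-4-en-1-yne | C#CC/C=C\CCCCC | intermediate
10 | (4Z)-deca-1,4-dien-2-yl acetate | C=C(OC(C)=O)C/C=C\CCCCC | intermediate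
11 | lithium (4Z)-deca-1,4-dien-2-olate | [Li+].[O-]C(=C)C/C=C\CCCCC | intermediate
12 | lithium (7Z)-3-{[tert-butyl(dimethyl)silyl]oxy}-2-chloro-5-oxo-1-(phenylsulfanyl)trideca-2,7-dien-1-ide | [Li+].CCCCC/C=C\CC(=O)CC(O[Si](C)(C)C(C)(C)C)=C(Cl)[CH-]Sc1ccccc1 | intermediate
13 | tert-butyl({2-chloro-4-[(2Z)-oct-2-en-1-yl]-3-(phenylsulfanyl)-4-[(triethylsilyl)oxy]cyclopent-1-en-1-yl}oxy)dimethylsilane (racemic; both epimers at the sulfur-bearing carbon) | CCCCC/C=C\CC1(O[Si](CC)(CC)CC)CC(O[Si](C)(C)C(C)(C)C)=C(Cl)C1Sc1ccccc1 | intermediate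
14 | 2-chloro-4-[(2Z)-oct-2-en-1-yl]-3-(phenylsulfanyl)-4-[(triethylsilyl)oxy]cyclopentan-1-one (racemic, diastereomer mixture) | CCCCC/C=C\CC1(O[Si](CC)(CC)CC)CC(=O)C(Cl)C1Sc1ccccc1 | intermediate
15 | 2-chloro-4-[(2Z)-oct-2-en-1-yl]-3-(phenylsulfinyl)-4-[(triethylsilyl)oxy]cyclopentan-1-one (racemic, diastereomer mixture) | CCCCC/C=C\CC1(O[Si](CC)(CC)CC)CC(=O)C(Cl)C1S(=O)c1ccccc1 | intermediate
16 | 2-chloro-4-[(2Z)-oct-2-en-1-yl]-4-[(triethylsilyl)oxy]cyclopent-2-en-1-one (racemic) | CCCCC/C=C\CC1(O[Si](CC)(CC)CC)C=C(Cl)C(=O)C1 | intermediate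
17 | (1R,4S)-2-chloro-4-[(2Z)-oct-2-en-1-yl]-4-[(triethylsilyl)oxy]cyclopent-2-en-1-ol | CCCCC/C=C\C[C@@]1(O[Si](CC)(CC)CC)C=C(Cl)[C@H](O)C1 | intermediate
18 | (4S)-2-chloro-4-[(2Z)-oct-2-en-1-yl]-4-[(triethylsilyl)oxy]cyclopent-2-en-1-one | CCCCC/C=C\C[C@@]1(O[Si](CC)(CC)CC)C=C(Cl)C(=O)C1 | intermediate
19 | lithium (Z)-{(5R)-3-chloro-5-[(2Z)-oct-2-en-1-yl]-2-oxo-5-[(triethylsilyl)oxy]cyclopent-3-en-1-ylidene}methanolate | [Li+].CCCCC/C=C\C[C@@]1(O[Si](CC)(CC)CC)C=C(Cl)C(=O)/C1=C\[O-] | intermediate
20 | (Z)-{(5R)-3-chloro-5-[(2Z)-oct-2-en-1-yl]-2-oxo-5-[(triethylsilyl)oxy]cyclopent-3-en-1-ylidene}methyl trifluoromethanesulfonate (same spatial arrangement at the carbinol carbon as 4S in 18; the descriptor changes because the ranking of the ring neighbours changes) | CCCCC/C=C\C[C@@]1(O[Si](CC)(CC)CC)C=C(Cl)C(=O)/C1=C\OS(=O)(=O)C(F)(F)F | intermediate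
21 | methyl hex-5-ynoate | C#CCCCC(=O)OC | starting material
22 | methyl (5E)-6-(4,4,5,5-tetramethyl-1,3,2-dioxaborolan-2-yl)hex-5-enoate | COC(=O)CCC/C=C/B1OC(C)(C)C(C)(C)O1 | intermediate
23 | methyl (5E,7Z,12R,14Z)-10-chloro-9-oxo-12-[(triethylsilyl)oxy]prosta-5,7,10,14-tetraen-1-oate | CCCCC/C=C\C[C@@]1(O[Si](CC)(CC)CC)C=C(Cl)C(=O)/C1=C\C=C\CCCC(=O)OC | intermediate
24 | methyl (5E,7Z,12R,14Z)-10-chloro-12-hydroxy-9-oxoprosta-5,7,10,14-tetraen-1-oate | CCCCC/C=C\C[C@@]1(O)C=C(Cl)C(=O)/C1=C\C=C\CCCC(=O)OC | intermediate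
25 | methyl (5E,7Z,12R,14Z)-12-acetoxy-10-chloro-9-oxoprosta-5,7,10,14-tetraen-1-oate | CCCCC/C=C\C[C@@]1(OC(C)=O)C=C(Cl)C(=O)/C1=C\C=C\CCCC(=O)OC | target

**Step count and risks**

Total step count: 16. Longest linear sequence: 12 steps (1, 2, 3, 4, 8, 9, 10, 11, 12, 14, 15, 16).

Most likely to fail, in this order: step 8, step 12, step 10.

Step 8. The enolate may add in conjugate fashion to the sulfur-bearing carbon of the α-chloro acylsilane with loss of thiophenolate, or the siloxyallyl anion may be quenched by proton transfer from the doubly activated C13 methylene before it closes on C12. The fallback moves the chlorine to a later stage and sets out from 4 and 10. The annulation is run with the chlorine-free acylsilane 4 and enolate 11 under the conditions of step 8 to give tert-butyldimethyl({4-[(2Z)-oct-2-en-1-yl]-3-(phenylsulfanyl)-4-[(triethylsilyl)oxy]cyclopent-1-en-1-yl}oxy)silane F1. Buffered fluoride, sulfide oxidation and sulfoxide elimination as in step 9 give 4-[(2Z)-oct-2-en-1-yl]-4-[(triethylsilyl)oxy]cyclopent-2-en-1-one F2. Nucleophilic epoxidation (H2O2, NaOH, MeOH, 0 °C) gives 4-[(2Z)-oct-2-en-1-yl]-4-[(triethylsilyl)oxy]-6-oxabicyclo[3.1.0]hexan-2-one F3. Chloride opening at C10 (LiCl, AcOH, THF) gives 2-chloro-3-hydroxy-4-[(2Z)-oct-2-en-1-yl]-4-[(triethylsilyl)oxy]cyclopentan-1-one F4, which should lose water on warming in the same medium and return to the route at 16.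

Step 12. O-sulfonylation may occur without chelate control, so that the Z geometry of the enol triflate is lost, or the C8 enolate may expel the C12 silyloxy group.

Step 10. Incomplete catalyst control in the reduction of the mismatched enantiomer would carry the wrong C12 antipode into the collected diastereomer and erode the enantiomeric purity. The fallback sets out from 16: the racemate is resolved directly by preparative chromatography on a chiral stationary phase, and the (4S) enantiomer returns to the route at 18, so steps 10 and 11 are left out. No new compound is made (F0).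

Further compounds
F1 | step 8 | tert-butyldimethyl({4-[(2Z)-oct-2-en-1-yl]-3-(phenylsulfanyl)-4-[(triethylsilyl)oxy]cyclopent-1-en-1-yl}oxy)silane (racemic) | CCCCC/C=C\CC1(O[Si](CC)(CC)CC)CC(O[Si](C)(C)C(C)(C)C)=CC1Sc1ccccc1
F2 | step 8 | 4-[(2Z)-oct-2-en-1-yl]-4-[(triethylsilyl)oxy]cyclopent-2-en-1-one (racemic) | CCCCC/C=C\CC1(O[Si](CC)(CC)CC)C=CC(=O)C1
F3 | step 8 | 4-[(2Z)-oct-2-en-1-yl]-4-[(triethylsilyl)oxy]-6-oxabicyclo[3.1.0]hexan-2-one (racemic) | CCCCC/C=C\CC1(O[Si](CC)(CC)CC)CC(=O)C2OC12
F4 | step 8 | 2-chloro-3-hydroxy-4-[(2Z)-oct-2-en-1-yl]-4-[(triethylsilyl)oxy]cyclopentan-1-one (racemic) | CCCCC/C=C\CC1(O[Si](CC)(CC)CC)CC(=O)C(Cl)C1O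
F0 | step 10 | none | none
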